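**Retrosynthetic overview**
1. Feature: in the pentasubstituted benzo ring A, the ring oxygen O1 (on C8a) and the carbonyl carbon C4 (on C4a) sit on adjacent carbons. One carboxylic acid can therefore deliver both across an aryne spanning C4a and C8a; C5 (OMe) flanks C4a and C8 (piperidinyl) flanks C8a.
2. Cutting C8a–O1, C4a–C4 and O1–C2 gives silyl triflate 18 and 3-phenylpropiolic acid 19. The pyranone ring C is the last ring formed; ring B arrives with the acid.
3. 18 comes from N-Boc resorcinol 12 by bromination of its symmetric ring, O-to-C silyl shift with triflation, and MOM capping. The bromine position tells the two hydroxyls apart.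
4. 12 comes from aldehyde 4 by sulfinimine formation, auxiliary-controlled addition of a 4-chlorobutyl Grignard reagent (sets piperidine C2 as R) and N-alkylative closure of the piperidine ring (step 5).
5. 4 comes from 5-methoxyresorcinol (ring A, purchased) by bis-MOM protection and directed lithiation/formylation.

Key step: step 10

Assumption: the stereocentre reads as R from the SMILES, and the (S)-sulfinyl auxiliary is chosen from the usual magnesium chelate model; the configuration of 9 is to be confirmed before it is carried on.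

Step 1
Reactants: 1 5-methoxyresorcinol
Product: 2 1-methoxy-3,5-bis(methoxymethoxy)benzene
Conditions: NaH, MOMCl, DMF, 0 °C → rt
Reagents that add atoms: chloromethyl methyl ether COCCl
Why: Williamson-type O-alkylation of both phenoxides gives the two strong ortho-directing acetal groups needed for step 2.

Step 2
Reactants: 2 1-methoxy-3,5-bis(methoxymethoxy)benzene
Product: 4 4-methoxy-2,6-bis(methoxymethoxy)benzaldehyde, via aryllithium 3 (not isolated)
Conditions: n-BuLi, TMEDA, THF, 0 °C; DMF, 0 °C → rt; H2O
Reagents that add atoms: N,N-dimethylformamide CN(C)C=O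
Why: Directed ortho-metalation should occur at the ring position held between the two MOM ethers, in preference to the positions next to the weaker methoxy director, and DMF formylates the aryllithium.

Step 3
Reactants: 4 4-methoxy-2,6-bis(methoxymethoxy)benzaldehyde; 5 (S)-2-methylpropane-2-sulfinamide
Product: 6 (S,E)-N-[4-methoxy-2,6-bis(methoxymethoxy)benzylidene]-2-methylpropane-2-sulfinamide
Conditions: Ti(OEt)4, THF, 60 °C
Reagents that add atoms: none
Why: Ellman condensation, with Ti(OEt)4 as Lewis acid and water scavenger, should convert the hindered non-enolisable aldehyde into the E-sulfinimine.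

Step 4
Reactants: 6 the sulfinimine; 7 1-bromo-4-chlorobutane
Product: 9 (S)-N-[(1R)-5-chloro-1-[4-methoxy-2,6-bis(methoxymethoxy)phenyl]pentyl]-2-methylpropane-2-sulfinamide, via Grignard reagent 8 (not isolated)
Conditions: 7, Mg, Et2O, 35 °C; then 6, CH2Cl2, −78 → −20 °C; NH4Cl aq
Reagents that add atoms: none
Why: Ellman 1,2-addition of a Grignard reagent in a non-coordinating solvent proceeds through a six-membered chair with magnesium on the sulfinyl oxygen, so the (S)-sulfinyl group should deliver the alkyl group to the Re face of the imine and set the benzylic carbon as R; the two ortho MOM ethers lie symmetrically on both faces of the twisted aryl ring and should not bias the face, and the minor diastereomer is removed by chromatography or crystallisation.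

Step 5
Reactants: 9 the chloro sulfinamide
Product: 10 (2R)-1-[(S)-tert-butylsulfinyl]-2-[4-methoxy-2,6-bis(methoxymethoxy)phenyl]piperidine
Conditions: NaH, DMF, 0 °C → rt
Reagents that add atoms: none
Why: Intramolecular SN2 N-alkylation (6-exo-tet) of the sulfinamide anion on the primary chloride closes the piperidine ring without touching the stereocentre.

Step 6
Reactants: 10 the N-sulfinyl piperidine
Product: 12 tert-butyl (2R)-2-(2,6-dihydroxy-4-methoxyphenyl)piperidine-1-carboxylate, via aminodiol hydrochloride 11 (not isolated)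
Conditions: HCl (4 M in dioxane), MeOH, 0 °C → rt; evaporate; Boc2O, NaHCO3, THF/H2O, rt
Reagents that add atoms: di-tert-butyl dicarbonate CC(C)(C)OC(=O)OC(=O)OC(C)(C)C
Why: Acid methanolysis cleaves the N–S bond and both MOM acetals, and the ammonium salt is then Boc-protected chemoselectively on nitrogen under bicarbonate; the protonated nitrogen and the low temperature should keep the benzylic C–N bond from ionising.

Step 7
Reactants: 12 the N-Boc resorcinol
Product: 13 tert-butyl (2R)-2-(3-bromo-2,6-dihydroxy-4-methoxyphenyl)piperidine-1-carboxylate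
Conditions: NBS (1.0 equiv), CH2Cl2, −78 → −20 °C
Reagents that add atoms: N-bromosuccinimide O=C1CCC(=O)N1Br
Why: Electrophilic aromatic bromination; the two free ring positions are equivalent through the local twofold axis of the aryl group, so monobromination can give only one constitutional isomer, with bromine ortho to one hydroxyl and para to the other.

Step 8
Reactants: 13 the bromo resorcinol
Product: 17 tert-butyl (2R)-2-[6-hydroxy-4-methoxy-2-(trifluoromethylsulfonyloxy)-3-(trimethylsilyl)phenyl]piperidine-1-carboxylate, via bis(trimethylsilyl) ether 14 (not isolated), via lithium silylphenoxide 15 (not isolated), via silyl ether triflate 16 (not isolated)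
Conditions: HMDS, THF, 65 °C, evaporate; n-BuLi, THF, −78 °C; Tf2O, −78 → 0 °C; NaHCO3 aq; K2CO3 (cat.), MeOH, 0 °C
Reagents that add atoms: hexamethyldisilazane C[Si](C)(C)N[Si](C)(C)C; trifluoromethanesulfonic anhydride O=S(=O)(OS(=O)(=O)C(F)(F)F)C(F)(F)F
Why: One-pot O-silylation, bromine–lithium exchange, retro-Brook 1,3 O-to-C silyl shift from the only ortho silyloxy group and O-triflation of the released phenoxide is the standard way to 2-silylaryl triflates; the exchange at −78 °C should outrun deprotonation next to the carbamate, and the remote aryl silyl ether is methanolysed in work-up, so the two hydroxyls are differentiated by mechanism.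

Step 9
Reactants: 17 the phenol silyl triflate
Product: 18 tert-butyl (2R)-2-[4-methoxy-6-(methoxymethoxy)-2-(trifluoromethylsulfonyloxy)-3-(trimethylsilyl)phenyl]piperidine-1-carboxylate
Conditions: MOMCl, iPr2NEt, CH2Cl2, 0 °C → rt
Reagents that add atoms: chloromethyl methyl ether COCCl
Why: MOM protection of the remaining phenol removes the one nucleophile that would otherwise intercept the aryne.

Step 10
Reactants: 18 the silyl triflate; 19 3-phenylpropiolic acid
Product: 22 tert-butyl (2R)-2-[5-methoxy-7-(methoxymethoxy)-4-oxo-2-phenyl-4H-chromen-8-yl]piperidine-1-carboxylate, via aryne 20 (not isolated), via ynone phenoxide 21 (not isolated)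
Conditions: 19 (1.5 equiv), CsF (4 equiv), THF, 125 °C, sealed tube
Reagents that add atoms: none
Why: Fluoride attacks silicon and expels triflate to give aryne 20, the cesium carboxylate oxygen adds to C8a, and the aryl anion at C4a attacks the ester carbonyl through a four-membered alkoxide that fragments to the C4a ketone and the C8a phenoxide 21. The closest known reaction is aryne insertion into the C–O bond of carboxylic acids giving 2-hydroxyaryl ketones, which with arylpropiolic acids runs on to flavones. Ring C closes by 6-endo-dig oxa-Michael addition of the phenoxide to the ynone β-carbon, and the resulting vinyl anion is protonated by bifluoride to give the 4-pyranone. No stereocentre is formed, and the existing one is a non-acidic benzylic carbamate C–H that fluoride should not touch. The step needs oxygen at C8a and the acyl carbon at C4a: the C5 methoxy group polarises and distorts the aryne so that the nucleophile adds to the distal carbon C8a and the carbanion forms at C4a. That electronic bias has to outweigh the steric shielding of C8a by the piperidinyl carbamate and the weak opposing pull of the C7 ether.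

Step 11
Reactants: 22 the protected flavone
Product: 23 7-hydroxy-5-methoxy-2-phenyl-8-[(2R)-piperidin-2-yl]-4H-chromen-4-one
Conditions: HCl (4 M in dioxane), MeOH, 0 °C → rt; NaHCO3 aq
Reagents that add atoms: none
Why: Acid methanolysis of the MOM acetal and acidolysis of the Boc carbamate occur together, and because ring A is deactivated by the chromone carbonyl the benzylic C–N bond should not ionise at or below room temperature, so the R centre is kept.

**Compound list**
1 | 5-methoxyresorcinol | COc1cc(O)cc(O)c1 | starting material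
2 | 1-methoxy-3,5-bis(methoxymethoxy)benzene | COCOc1cc(OC)cc(OCOC)c1 | intermediate
3 | [4-methoxy-2,6-bis(methoxymethoxy)phenyl]lithium | [Li]c1c(OCOC)cc(OC)cc1OCOC | intermediate
4 | 4-methoxy-2,6-bis(methoxymethoxy)benzaldehyde | O=Cc1c(OCOC)cc(OC)cc1OCOC | intermediate
5 | (S)-2-methylpropane-2-sulfinamide | CC(C)(C)[S@](=O)N | starting material
6 | (S,E)-N-[4-methoxy-2,6-bis(methoxymethoxy)benzylidene]-2-methylpropane-2-sulfinamide | CC(C)(C)[S@](=O)/N=C/c1c(OCOC)cc(OC)cc1OCOC | intermediate
7 | 1-bromo-4-chlorobutane | ClCCCCBr | starting material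
8 | 4-chlorobutylmagnesium bromide | ClCCCC[Mg]Br | intermediate
9 | (S)-N-[(1R)-5-chloro-1-[4-methoxy-2,6-bis(methoxymethoxy)phenyl]pentyl]-2-methylpropane-2-sulfinamide | CC(C)(C)[S@](=O)N[C@H](CCCCCl)c1c(OCOC)cc(OC)cc1OCOC | intermediate
10 | (2R)-1-[(S)-tert-butylsulfinyl]-2-[4-methoxy-2,6-bis(methoxymethoxy)phenyl]piperidine | CC(C)(C)[S@](=O)N1CCCC[C@@H]1c1c(OCOC)cc(OC)cc1OCOC | intermediate
11 | (2R)-2-(2,6-dihydroxy-4-methoxyphenyl)piperidine hydrochloride | COc1cc(O)c([C@H]2CCCCN2)c(O)c1.Cl | intermediate
12 | tert-butyl (2R)-2-(2,6-dihydroxy-4-methoxyphenyl)piperidine-1-carboxylate | COc1cc(O)c([C@H]2CCCCN2C(=O)OC(C)(C)C)c(O)c1 | intermediate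
13 | tert-butyl (2R)-2-(3-bromo-2,6-dihydroxy-4-methoxyphenyl)piperidine-1-carboxylate | COc1cc(O)c([C@H]2CCCCN2C(=O)OC(C)(C)C)c(O)c1Br | intermediate
14 | tert-butyl (2R)-2-[3-bromo-4-methoxy-2,6-bis(trimethylsilyloxy)phenyl]piperidine-1-carboxylate | COc1cc(O[Si](C)(C)C)c([C@H]2CCCCN2C(=O)OC(C)(C)C)c(O[Si](C)(C)C)c1Br | intermediate
15 | lithium 2-[(2R)-1-Boc-piperidin-2-yl]-5-methoxy-6-(trimethylsilyl)-3-(trimethylsilyloxy)phenoxide | [Li+].COc1cc(O[Si](C)(C)C)c([C@H]2CCCCN2C(=O)OC(C)(C)C)c([O-])c1[Si](C)(C)C | intermediate
16 | tert-butyl (2R)-2-[4-methoxy-2-(trifluoromethylsulfonyloxy)-3-(trimethylsilyl)-6-(trimethylsilyloxy)phenyl]piperidine-1-carboxylate | COc1cc(O[Si](C)(C)C)c([C@H]2CCCCN2C(=O)OC(C)(C)C)c(OS(=O)(=O)C(F)(F)F)c1[Si](C)(C)C | intermediate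
17 | tert-butyl (2R)-2-[6-hydroxy-4-methoxy-2-(trifluoromethylsulfonyloxy)-3-(trimethylsilyl)phenyl]piperidine-1-carboxylate | COc1cc(O)c([C@H]2CCCCN2C(=O)OC(C)(C)C)c(OS(=O)(=O)C(F)(F)F)c1[Si](C)(C)C | intermediate
18 | tert-butyl (2R)-2-[4-methoxy-6-(methoxymethoxy)-2-(trifluoromethylsulfonyloxy)-3-(trimethylsilyl)phenyl]piperidine-1-carboxylate | COc1cc(OCOC)c([C@H]2CCCCN2C(=O)OC(C)(C)C)c(OS(=O)(=O)C(F)(F)F)c1[Si](C)(C)C | intermediate
19 | 3-phenylpropiolic acid | OC(=O)C#Cc1ccccc1 | starting material
20 | aryne: tert-butyl (2R)-2-[3-methoxy-5-(methoxymethoxy)-1,2-didehydrobenzen-6-yl]piperidine-1-carboxylate | COC1=CC(OCOC)=C([C@H]2CCCCN2C(=O)OC(C)(C)C)C#C1 | intermediate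
21 | cesium 2-[(2R)-1-Boc-piperidin-2-yl]-5-methoxy-3-(methoxymethoxy)-6-(3-phenylprop-2-ynoyl)phenoxide | [Cs+].COc1cc(OCOC)c([C@H]2CCCCN2C(=O)OC(C)(C)C)c([O-])c1C(=O)C#Cc1ccccc1 | intermediate
22 | tert-butyl (2R)-2-[5-methoxy-7-(methoxymethoxy)-4-oxo-2-phenyl-4H-chromen-8-yl]piperidine-1-carboxylate | COc1cc(OCOC)c([C@H]2CCCCN2C(=O)OC(C)(C)C)c2oc(-c3ccccc3)cc(=O)c12 | intermediate
23 | 7-hydroxy-5-methoxy-2-phenyl-8-[(2R)-piperidin-2-yl]-4H-chromen-4-one | COc1cc(O)c([C@H]2CCCCN2)c2oc(-c3ccccc3)cc(=O)c12 | target

**Step count**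
Total steps: 11. Longest linear sequence: 11 (from 5-methoxyresorcinol).

**Steps most likely to fail**

Step 10. The carboxylate may add at the wrong aryne terminus (C4a) because the piperidinyl carbamate shields C8a, or the aryl anion may be protonated before the acyl shift, leaving an O-aryl ester. The fallback builds the same C4a–C4 bond by an aryllithium and sets out from 13. Both hydroxyls are capped (MOMCl, iPr2NEt) to give tert-butyl (2R)-2-[3-bromo-4-methoxy-2,6-bis(methoxymethoxy)phenyl]piperidine-1-carboxylate F1. Bromine–lithium exchange (n-BuLi, THF, −78 °C) and addition to 3-phenylpropiolaldehyde give tert-butyl (2R)-2-[3-(1-hydroxy-3-phenylprop-2-yn-1-yl)-4-methoxy-2,6-bis(methoxymethoxy)phenyl]piperidine-1-carboxylate F2, as a mixture of carbinol epimers that are both used. MnO2 oxidation gives tert-butyl (2R)-2-[4-methoxy-2,6-bis(methoxymethoxy)-3-(3-phenylprop-2-ynoyl)phenyl]piperidine-1-carboxylate F3. HCl in MeOH then removes both MOM groups and the Boc group, and the freed 2-hydroxyaryl ynone should close 6-endo under the same acid. The fallback comes back to the route at the target 23.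

Step 4. Facial selectivity may be poor or reversed if an ortho MOM oxygen competes with the sulfinyl oxygen for magnesium, and addition to the hindered, electron-rich imine may be slow. The fallback sets the stereocentre by catalytic hydrogenation and sets out from 2 through aryllithium 3. Transmetalation with ZnCl2 and Negishi coupling with 2-bromopyridine (Pd2(dba)3, XPhos, THF, 60 °C) give 2-[4-methoxy-2,6-bis(methoxymethoxy)phenyl]pyridine F4. Benzyl bromide (MeCN, 80 °C) gives 1-benzyl-2-[4-methoxy-2,6-bis(methoxymethoxy)phenyl]pyridinium bromide F5. Iridium-catalysed asymmetric hydrogenation ([Ir(cod)Cl]2, a chiral bisphosphine of the SynPhos type, H2 40 bar, ligand antipode chosen in a trial run) gives (2R)-1-benzyl-2-[4-methoxy-2,6-bis(methoxymethoxy)phenyl]piperidine F6; its enantiomeric purity can be raised by crystallising a salt with a chiral acid if needed. Hydrogenolysis (H2, Pd(OH)2/C, MeOH) gives (2R)-2-[4-methoxy-2,6-bis(methoxymethoxy)phenyl]piperidine F7. HCl in MeOH then gives 11, where the route is rejoined for the Boc protection of step 6.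

Step 8. The triflating agent may be consumed unselectively in the presence of the second silyl ether and the carbamate, the doubly flanked lithium phenoxide may be triflated incompletely, or the carbon-bound silyl group may be lost in work-up. The fallback separates the three events, sets out from 13 and puts the triflate on last. Silylation and bromine–lithium exchange as in step 8, but with a methanolic K2CO3 quench in place of Tf2O, give tert-butyl (2R)-2-[2,6-dihydroxy-4-methoxy-3-(trimethylsilyl)phenyl]piperidine-1-carboxylate F8. One equivalent of MOMCl with iPr2NEt should cap the less hindered hydroxyl, the one not flanked by the silyl group, to give tert-butyl (2R)-2-[2-hydroxy-4-methoxy-6-(methoxymethoxy)-3-(trimethylsilyl)phenyl]piperidine-1-carboxylate F9. KHMDS and PhNTf2 (THF, −78 °C → rt) then triflate the isolated phenol. The fallback comes back to the route at 18.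

**Further compounds**
F1 | step 10 | tert-butyl (2R)-2-[3-bromo-4-methoxy-2,6-bis(methoxymethoxy)phenyl]piperidine-1-carboxylate | COc1cc(OCOC)c([C@H]2CCCCN2C(=O)OC(C)(C)C)c(OCOC)c1Br
F2 | step 10 | tert-butyl (2R)-2-[3-(1-hydroxy-3-phenylprop-2-yn-1-yl)-4-methoxy-2,6-bis(methoxymethoxy)phenyl]piperidine-1-carboxylate | COc1cc(OCOC)c([C@H]2CCCCN2C(=O)OC(C)(C)C)c(OCOC)c1C(O)C#Cc1ccccc1
F3 | step 10 | tert-butyl (2R)-2-[4-methoxy-2,6-bis(methoxymethoxy)-3-(3-phenylprop-2-ynoyl)phenyl]piperidine-1-carboxylate | COc1cc(OCOC)c([C@H]2CCCCN2C(=O)OC(C)(C)C)c(OCOC)c1C(=O)C#Cc1ccccc1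
F4 | step 4 | 2-[4-methoxy-2,6-bis(methoxymethoxy)phenyl]pyridine | COCOc1cc(OC)cc(OCOC)c1-c1ccccn1
F5 | step 4 | 1-benzyl-2-[4-methoxy-2,6-bis(methoxymethoxy)phenyl]pyridinium bromide | COCOc1cc(OC)cc(OCOC)c1-c1cccc[n+]1Cc1ccccc1.[Br-]
F6 | step 4 | (2R)-1-benzyl-2-[4-methoxy-2,6-bis(methoxymethoxy)phenyl]piperidine | COCOc1cc(OC)cc(OCOC)c1[C@H]2CCCCN2Cc3ccccc3
F7 | step 4 | (2R)-2-[4-methoxy-2,6-bis(methoxymethoxy)phenyl]piperidine | COCOc1cc(OC)cc(OCOC)c1[C@H]2CCCCN2
F8 | step 8 | tert-butyl (2R)-2-[2,6-dihydroxy-4-methoxy-3-(trimethylsilyl)phenyl]piperidine-1-carboxylate | COc1cc(O)c([C@H]2CCCCN2C(=O)OC(C)(C)C)c(O)c1[Si](C)(C)C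
F9 | step 8 | tert-butyl (2R)-2-[2-hydroxy-4-methoxy-6-(methoxymethoxy)-3-(trimethylsilyl)phenyl]piperidine-1-carboxylate | COc1cc(OCOC)c([C@H]2CCCCN2C(=O)OC(C)(C)C)c(O)c1[Si](C)(C)C
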